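**Retrosynthetic overview**
1. The anisoate is cut last at O–C10, and the C10 carbinol is traced back to syn-selective reduction of a 5-hydroxy-dauc-8-en-10-one.
2. Feature the strategy rests on: in the seven-membered ring (C1, C10, C9, C8, C7, C6, C5) the tertiary carbinol C5 and the methyl-bearing olefinic C8 are 1,4-related and C10 is the centre of the arc C1–C10–C9. That ring is therefore a β-eliminated 8-oxabicyclo[3.2.1]octan-3-one: C5–C6–C7–C8 and the C5 oxygen are a 2-methylfuran, and C1–C10–C9 is an oxyallyl cation.
3. Key disconnection: intramolecular furan–oxyallyl (4+3) cycloaddition of a furan-tethered chloromethyl ketone (bonds C1–C5 and C9–C8), then hydrogenation of C6=C7 and opening of the C8–O bond.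
4. The chloroketone comes from an (R)-β-furyl aldehyde by Horner–Wadsworth–Emmons olefination, conjugate reduction and chloromethyllithium; C4 of the aldehyde is set by organocatalytic Friedel–Crafts addition of 2-methylfuran to (E)-4-methylpent-2-enal.
5. Ring order: the furan is bought; cyclopentane and cycloheptane close together in the (4+3) step as an oxygen-bridged tricycle; the bridge is then opened; the anisoyl ring is attached last.

Key step: step 5

Remark: atoms are numbered as in daucane (C1 angular-methyl fusion carbon, C2, C3, C4 isopropyl carbon, C5 oxygenated fusion carbon, C6, C7, C8 ring-methyl carbon, C9, C10). Compounds 6 and 7 are carried as epimer mixtures at the carbon that becomes C1, which is planar in cation 8.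

**Step 1**
Reactants: 1 2-methylfuran; 2 (E)-4-methylpent-2-enal
Product: 3 (R)-4-methyl-3-(5-methylfuran-2-yl)pentanal
Conditions: (2R,5R)-5-benzyl-2-tert-butyl-3-methylimidazolidin-4-one·CF3CO2H (20 mol %), 1 (3 equiv), CH2Cl2/i-PrOH, −40 °C
Reagents that add atoms: none
Why: Enantioselective iminium-catalysed Friedel–Crafts conjugate addition, in which the free α-position of 1 adds to the β-carbon of the (E)-iminium ion of 2 on the face left open by the catalyst benzyl group; the (2R,5R) catalyst is expected to set C4 as R because the (2S,5S) antipode directs heteroarenes to the opposite face, and the sense is to be confirmed on the first batch.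

**Step 2**
Reactants: 3 (R)-4-methyl-3-(5-methylfuran-2-yl)pentanal; 4 triethyl 2-phosphonopropionate
Product: 5 ethyl (2E,5R)-2,6-dimethyl-5-(5-methylfuran-2-yl)hept-2-enoate
Conditions: NaH, THF, 0 °C to rt
Reagents that add atoms: none
Why: Horner–Wadsworth–Emmons olefination joins C2 to C1 with its methyl group; the stereocentre is β to the aldehyde and cannot epimerise, and the alkene geometry is of no consequence because the alkene is reduced next.

**Step 3**
Reactants: 5 ethyl (2E,5R)-2,6-dimethyl-5-(5-methylfuran-2-yl)hept-2-enoate
Product: 6 ethyl (2RS,5R)-2,6-dimethyl-5-(5-methylfuran-2-yl)heptanoate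
Conditions: NiCl2·6H2O (0.3 equiv), NaBH4, EtOH, 0 °C
Reagents that add atoms: none
Why: Nickel boride conjugate reduction saturates only the ester-conjugated alkene and leaves the aromatic furan and the ester untouched (ethanol as solvent avoids ester exchange); the new α-centre is formed without control, which does not matter.

**Step 4**
Reactants: 6 ethyl (2RS,5R)-2,6-dimethyl-5-(5-methylfuran-2-yl)heptanoate
Product: 7 (3RS,6R)-1-chloro-3,7-dimethyl-6-(5-methylfuran-2-yl)octan-2-one
Conditions: ICH2Cl, MeLi·LiBr added slowly (Barbier mode), THF, −78 °C; AcOH quench at −78 °C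
Reagents that add atoms: chloroiodomethane ClCI
Why: Chloromethyllithium, made in situ by iodine–lithium exchange, adds once to the α-branched ester to give a tetrahedral lithium hemiketal that is stable at −78 °C and collapses to the chloromethyl ketone only on acidic quench (carbenoid homologation of an ester); this supplies C9 with its leaving group without any electrophilic halogenation that the furan would not survive.

**Step 5**
Reactants: 7 (3RS,6R)-1-chloro-3,7-dimethyl-6-(5-methylfuran-2-yl)octan-2-one
Product: 9 (1S,4R,5S,8R)-5,8-epoxydauc-6-en-10-one (oxygen bridge C5–O–C8; C1 methyl and C4 isopropyl on the cyclopentane face that carries the C5–O bond), via oxyallyl cation 8 (not isolated)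
Conditions: NaOCH2CF3 (1.5 equiv), CF3CH2OH (high dilution), 0 °C to rt
Reagents that add atoms: none
Why: Trifluoroethoxide removes the C1 proton of 7 and the enolate loses chloride from C9 to give oxyallyl cation 8 (C1–C10(O)–C9), which the electron-rich 2,5-dialkylfuran held three atoms away captures across its two α-carbons; the closest known reaction type is the intramolecular furan–oxyallyl (4+3) cycloaddition of α-halo ketones under base in a fluorinated alcohol. The cyclopentane closes by bonding the fully substituted terminus C1 to furan carbon C5, with the tether in the outside position of the W-shaped cation because a three-atom tether cannot reach from the inside position; the cycloheptenone closes as the (4+3) annulation by bonding C9 to C8, concerted or by enolate capture of the furan-derived oxocarbenium ion, and the furan oxygen remains as the C5–O–C8 bridge. C5 (and the C8 bridgehead, lost later) is set by the furan face that is attacked: allylic 1,3-strain keeps the C4–H on the side of the furan C6–H and the isopropyl group on the side of the ring oxygen, so the tether delivers the cation to the face that leaves isopropyl cis to the C5–O bond. C1 is set by the compact (endo) arrangement, in which the oxyallyl C10–O lies over C6=C7 and away from the furan oxygen, so that the outside tether becomes equatorial and the inside methyl ends syn to the oxygen bridge. The step therefore needs furan facial selectivity, secured by the C4 stereocentre next to the furan, and compact over extended geometry, which rests on the preference of weakly electrophilic sodium or hydrogen-bonded oxyallyls for the compact mode with furans and on the tether twisting away from the isopropyl group in that mode; this second selectivity is the least secure of the route. Because C1 is quaternary, the adduct ketone can enolise only toward C9, which fixes the direction of the later bridge opening.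

**Step 6**
Reactants: 9 (1S,4R,5S,8R)-5,8-epoxydauc-6-en-10-one
Product: 10 (1S,4R,5S,8S)-5,8-epoxydaucan-10-one
Conditions: H2 (1 atm), 10% Pd/C, EtOAc, rt
Reagents that add atoms: none
Why: Heterogeneous hydrogenation of the strained cis-disubstituted C6=C7 alkene is fast and leaves the ketone and the bridging ether intact; no stereocentre is created (C6 and C7 become CH2), and removing this alkene first prevents a dienone from forming when the bridge is opened.

**Step 7**
Reactants: 10 (1S,4R,5S,8S)-5,8-epoxydaucan-10-one
Product: 12 (1S,4R,5S)-5-hydroxydauc-8-en-10-one, via trimethylsilyl ether 11 (not isolated)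
Conditions: TMSOTf, Et3N, CH2Cl2, 0 °C to rt; then 1 M HCl, THF, 0 °C
Reagents that add atoms: none
Why: Soft enolisation can only give the C9=C10 silyl enol ether, and silyl activation of the bridge oxygen with push from the enol ether breaks the tertiary C8–O bond (β-elimination, a retro-oxa-Michael opening of an 8-oxabicyclo[3.2.1]octan-3-one) to give the conjugated C8=C9 enone with O5 silylated, so that no free β-alkoxide able to undergo retro-aldol cleavage is ever present; dilute acid then removes the trimethylsilyl group, the C8 stereocentre disappears and C1, C4 and C5 are untouched.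

**Step 8**
Reactants: 12 (1S,4R,5S)-5-hydroxydauc-8-en-10-one
Product: 13 (1R,4R,5S,10S)-dauc-8-ene-5,10-diol (C10–OH cis to C5–OH and to the C1 methyl)
Conditions: Et2BOMe, THF/MeOH (4:1), −78 °C; NaBH4, −78 °C; AcOH, then repeated evaporation from MeOH
Reagents that add atoms: none
Why: Narasaka–Prasad reduction, in which the diethylboron chelate between the C5 oxygen and the C10 carbonyl covers the face that carries the C5 oxygen and the angular methyl, so external borohydride adds to C10 from the opposite face (1,2-addition, favoured also by the fully substituted β-carbon C8) and sets C10 as S, a cyclic borinate across C5 and C10 being possible only for the cis-diol.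

**Step 9**
Reactants: 13 (1R,4R,5S,10S)-dauc-8-ene-5,10-diol; 14 4-methoxybenzoyl chloride
Product: 15 (1R,4R,5S,10S)-5-hydroxydauc-8-en-10-yl 4-methoxybenzoate (target CNP0158828.1)
Conditions: pyridine, DMAP (cat.), CH2Cl2, 0 °C to rt
Reagents that add atoms: none
Why: DMAP-catalysed acylation through the N-acylpyridinium ion esterifies the secondary allylic C10 hydroxyl with retention, while the tertiary C5 hydroxyl, flanked by the quaternary C1 and the isopropyl-bearing C4, should stay free.

**Compound list**
1 | 2-methylfuran | Cc1ccco1 | starting material
2 | (E)-4-methylpent-2-enal | CC(C)/C=C/C=O | starting material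
3 | (R)-4-methyl-3-(5-methylfuran-2-yl)pentanal | O=CC[C@H](C(C)C)c1ccc(C)o1 | intermediate
4 | triethyl 2-phosphonopropionate | CCOC(=O)C(C)P(=O)(OCC)OCC | starting material
5 | ethyl (2E,5R)-2,6-dimethyl-5-(5-methylfuran-2-yl)hept-2-enoate | CCOC(=O)/C(C)=C/C[C@H](C(C)C)c1ccc(C)o1 | intermediate
6 | ethyl (2RS,5R)-2,6-dimethyl-5-(5-methylfuran-2-yl)heptanoate | CCOC(=O)C(C)CC[C@H](C(C)C)c1ccc(C)o1 | intermediate
7 | (3RS,6R)-1-chloro-3,7-dimethyl-6-(5-methylfuran-2-yl)octan-2-one | ClCC(=O)C(C)CC[C@H](C(C)C)c1ccc(C)o1 | intermediate
8 | oxyallyl cation (2-oxidoallyl cation C1–C10–C9 tethered to the furan) | [CH2+]C([O-])=C(C)CC[C@H](C(C)C)c1ccc(C)o1 | intermediate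
9 | (1S,4R,5S,8R)-5,8-epoxydauc-6-en-10-one | O=C1C[C@]2(C)C=C[C@]3(O2)[C@@H](C(C)C)CC[C@]13C | intermediate
10 | (1S,4R,5S,8S)-5,8-epoxydaucan-10-one | O=C1C[C@]2(C)CC[C@]3(O2)[C@@H](C(C)C)CC[C@]13C | intermediate
11 | (1S,4R,5S)-5-(trimethylsilyloxy)dauc-8-en-10-one | O=C1C=C(C)CC[C@]2(O[Si](C)(C)C)[C@@H](C(C)C)CC[C@]12C | intermediate
12 | (1S,4R,5S)-5-hydroxydauc-8-en-10-one | O=C1C=C(C)CC[C@]2(O)[C@@H](C(C)C)CC[C@]12C | intermediate
13 | (1R,4R,5S,10S)-dauc-8-ene-5,10-diol | O[C@H]1C=C(C)CC[C@]2(O)[C@@H](C(C)C)CC[C@]12C | intermediate
14 | 4-methoxybenzoyl chloride | COc1ccc(C(Cl)=O)cc1 | starting material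
15 | (1R,4R,5S,10S)-5-hydroxydauc-8-en-10-yl 4-methoxybenzoate | COc1ccc(C(=O)O[C@H]2C=C(C)CC[C@]3(O)[C@@H](C(C)C)CC[C@]23C)cc1 | target

Total step count: 9
Longest linear sequence: 9 steps (from 1 and 2 to 15)

**Steps most likely to fail**

Step 5. Two processes may defeat it. Substitution of the primary chloride by the alkoxide, or Favorskii ring contraction, may outrun enolisation toward the hindered C1–H and ionisation. The cycloaddition may also pass through the extended instead of the compact arrangement, which would place the C1 methyl anti to the oxygen bridge. The fallback sets out from 6 and comes back to the route at 9; it generates the same oxyallyl unit reductively, without base or a protic nucleophile. Deprotonation of 6 with LDA in THF at −78 °C and chlorination of the ester enolate with hexachloroethane should give ethyl (2RS,5R)-2-chloro-2,6-dimethyl-5-(5-methylfuran-2-yl)heptanoate F1. Chloromethyllithium under the conditions of step 4 should convert it into (3RS,6R)-1,3-dichloro-3,7-dimethyl-6-(5-methylfuran-2-yl)octan-2-one F2. Treatment of F2 with NaI and copper powder in MeCN (halide exchange at C9, reductive enolate formation there, loss of the tertiary chloride from C1) should then close to 9. Enolisation toward C1 is no longer needed. The metal counter-ion (sodium and copper here, zinc with a Zn–Cu couple) becomes a handle on the compact-to-extended ratio, although this does not guarantee the C1 configuration.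

Step 8. Hydride may reach C10 from the face of the C5 oxygen, either by internal delivery from an alkoxyborohydride or by attack on an unchelated conformer if the tertiary hydroxyl is slow to bind boron. That would give the C10 epimer. The fallback sets out from 12 and comes back at 15; it corrects the centre by inversion instead of by a selective reduction. If the reduction delivers mainly (1R,4R,5S,10R)-dauc-8-ene-5,10-diol F6, Mitsunobu esterification (PPh3, DIAD, 4-methoxybenzoic acid, toluene, 0 °C to rt) should invert C10 and install the anisoate in one operation. The tertiary C5 hydroxyl does not take part.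

Step 7. After silyl activation the bridge may ionise at C8 and lose a proton from C7 or from the C8 methyl instead of through the enol ether, giving non-conjugated alkenes. On desilylation the free β-hydroxy ketone may undergo retro-aldol cleavage of C1–C5 and re-close with loss of the C1/C5 configuration. The fallback sets out from 10 and comes back at 15; it changes the protecting-group strategy so that the C5 oxygen is never free next to the ketone. Opening with TESOTf and Et3N in CH2Cl2 should give (1S,4R,5S)-5-(triethylsilyloxy)dauc-8-en-10-one F3, which is isolated. Luche reduction (NaBH4, CeCl3·7H2O, MeOH, −78 °C) from the face opposite the angular methyl and the silyloxy group should give (1R,4R,5S,10S)-5-(triethylsilyloxy)dauc-8-en-10-ol F4. Acylation with 14 (pyridine, DMAP) should give (1R,4R,5S,10S)-5-(triethylsilyloxy)dauc-8-en-10-yl 4-methoxybenzoate F5. HF·pyridine in THF then frees the C5 hydroxyl to give 15.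

**Further compounds**
F1 | step 5 | ethyl (2RS,5R)-2-chloro-2,6-dimethyl-5-(5-methylfuran-2-yl)heptanoate | CCOC(=O)C(C)(Cl)CC[C@H](C(C)C)c1ccc(C)o1
F2 | step 5 | (3RS,6R)-1,3-dichloro-3,7-dimethyl-6-(5-methylfuran-2-yl)octan-2-one | ClCC(=O)C(C)(Cl)CC[C@H](C(C)C)c1ccc(C)o1
F3 | step 7 | (1S,4R,5S)-5-(triethylsilyloxy)dauc-8-en-10-one | O=C1C=C(C)CC[C@]2(O[Si](CC)(CC)CC)[C@@H](C(C)C)CC[C@]12C
F4 | step 7 | (1R,4R,5S,10S)-5-(triethylsilyloxy)dauc-8-en-10-ol | O[C@H]1C=C(C)CC[C@]2(O[Si](CC)(CC)CC)[C@@H](C(C)C)CC[C@]12C
F5 | step 7 | (1R,4R,5S,10S)-5-(triethylsilyloxy)dauc-8-en-10-yl 4-methoxybenzoate | COc1ccc(C(=O)O[C@H]2C=C(C)CC[C@]3(O[Si](CC)(CC)CC)[C@@H](C(C)C)CC[C@]23C)cc1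
F6 | step 8 | (1R,4R,5S,10R)-dauc-8-ene-5,10-diol | O[C@@H]1C=C(C)CC[C@]2(O)[C@@H](C(C)C)CC[C@]12C
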